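The readings of target level off near 67% in teal and near 84% in grey, so at the same substrate concentration the level rises with the reagent charged, and the reckoning below takes the rest of the substrate to leave by the suspected route to side product.

| flask | substrate | reagent | remark | time |
|---|---|---|---|---|
| teal | 0.050 M | 3 equiv | run made earlier |  |
| violet | 0.050 M | 4.2 equiv | run made earlier |  |
| grey | 0.050 M | 6.6 equiv | run made earlier |  |
| amber | 0.025 M | 3 equiv | run made earlier |  |
| zeta | 0.050 M | 3.00 equiv | everything together at the start | 2.5 min |
| eta | 0.050 M (in portions, 5, over 1.0 min) | 3.00 equiv | first portion at the start, last at 1.0 min | 2.5 min |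
| epsilon | 0.050 M | 3.00 equiv (fed, over 1.0 min) | all else is in the flask from the start; the feed brings no volume worth counting | 2.5 min |
| delta | 0.050 M (fed, over 1.0 min) | 3.00 equiv | all else is in the flask from the start; the feed brings no volume worth counting | 2.5 min |

teal run (percent of the substrate charged)

| time / min | target / % |
|---|---|
| 0.500 | 38 |
| 1.00 | 53 |
| 1.50 | 63 |
| 2.00 | 67 |
| 2.50 | 66 |

violet run (percent of the substrate charged)

| time / s | target / % |
|---|---|
| 10.0 | 23 |
| 15.0 | 32 |
| 25.0 | 42 |
| 50.0 | 65 |
| 90.0 | 72 |

grey run (percent of the substrate charged)

| time / s | target / % |
|---|---|
| 20.0 | 52 |
| 40.0 | 73 |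
| 50.0 | 79 |
| 80.0 | 81 |
| 90.0 | 84 |

amber run (percent of the substrate charged)

| time / s | target / % |
|---|---|
| 10.0 | 5 |
| 15.0 | 12 |
| 25.0 | 20 |
| 50.0 | 32 |
| 90.0 | 38 |

(each reading ± 2 percentage points)

- on the list of suspects stand: substrate -> side product; substrate + reagent <-> target

- the flask with the highest amount of target, in percent of the substrate charged ("all alike" if they lie within 1.5 percentage points) (zeta / eta / epsilon / delta / all alike)
- final target, as a percentage of the substrate charged, in zeta
- final target, as a percentage of the substrate charged, in eta
- final target, as a percentage of the substrate charged, in epsilon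
- final target, as a percentage of the substrate charged, in delta

My own reckoning, before any result:

1. Let B be the reagent concentration, k the second-order rate constant of substrate + reagent, and j the first-order rate constant of substrate to side product. Leaving the way back aside, substrate goes to target at kB against j, so the share reaching target is reckoned as B/(B + B×), with B× = j/k.

2. Teal reads a share of 67% at a mean reagent of 0.133 M, the charge less half of what target took. Its ratio of side share to target share then gives the crossing concentration B× = 0.0656 M, the reagent level at which both routes run equally and control changes hands; B/B× is the selectivity factor. For grey, at 0.309 M, B× gives 82.5%, against the reading of 84%.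

3. Grey's reading of 52% at 20.0 s gives the total constant as a reading: kB + j = 0.0498 /s. So k = 0.133 /M/s and j = 0.00872 /s.

4. Zeta repeats teal, with a total constant of 0.0264 /s, and gives 65.7% target.

5. Delta is given the same share and is reckoned to hold 4.65% substrate at the end, which gives 63.9%. Eta, taken as a steady feed, gets the same figure. Zeta leads them by 1.8 percentage points; the margin is 1.5 points.

6. In epsilon the fed reagent, counted without what target takes, is reckoned to reach B× at 0.438 min, earlier than the end of the feed. Its mean over the feed, 0.0750 M, gives a share of 53.3% at a constant of 0.0187 /s. With the teal share afterwards, target comes to 55.8%.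

The forecast names zeta, with 66%, 64.5%, 51% and 64.5% for zeta, eta, epsilon and delta, and for epsilon, where it differs from my figure, it argues “reagent starts at zero, so early substrate drains to side product”.

The flasks give 66.2% in zeta, 64.4% in eta, 55.1% in epsilon and 64.5% in delta, so zeta stands first.

    substrate → side product (k = 0.00633 /s)
    substrate + reagent ⇌ target (K = 120 /M, k = 0.131 /M/s)

In zeta the relaxation half-life of substrate + reagent and target, both ways together at 2.50 min, is 0.687 min, shorter than the 2.5 min of the run, and target stands at 66.2% at 2.50 min but at 45.7% after 25.0 min, with side product at 52.1%. Zeta's final reagent, 0.117 M, is 1.78 times B×; for a neighbour of zeta with 12.0 equiv of reagent, all else as in zeta, B× gives a share of 89.8%, and that flask holds 90.0% target and 8.72% side product.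

(Readings and results come from a simulation with constants of no real substance, and the scatter is random.)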